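**The flask.** If a target stops growing while its substrate keeps falling, I ask what each lost unit of substrate has left behind. The dawn run follows the very flask in question, with the rival reagent fed over 8.0 min.

| flask | substrate | rival reagent | gas | remark | time |
|---|---|---|---|---|---|
| dawn | 0.65 M | 0.60 equiv (fed, over 8.0 min) | 120 mM (held) | the very flask that is asked about, followed so far; the fed solution adds 0.25 times the starting volume |  |
| flask | 0.65 M | 0.600 equiv (fed, over 8.0 min) | 120 mM (held) | the fed solution adds 0.25 times the starting volume | 12 h |

dawn run (percent of the substrate charged)

| time / h | target / % | substrate / % |
|---|---|---|
| 0.100 | 15 | 79 |
| 0.333 | 25 | 32 |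
| 0.833 | 24 | 5 |
| 2.50 | 24 | 3 |

(readings scatter by 1.5 percentage points)

- amounts are per litre of the starting volume; all of the dose is in the solution fed
- the earlier runs were read with a standard deviation of 1.5 percentage points
- at the start none of the gas is in solution

- time, not beyond 12 h, at which the flask holds most target
- the amount of target, in percent of the substrate charged, at that time
- earliest time at which at least nineteen twentieths of that best amount are there
- latest time at which they still are

**The contradiction.** Between 0.333 h and 0.833 h the dawn run lost 27 percentage points of substrate, yet the target reading went from 25% to 24%.

**My reckoning.** The target read per substrate lost at the last reading of the dawn run was 24.7%; I called this the late share. The same ratio read 71.4% at 0.100 h and 36.8% at 0.333 h, so it drifted down. At 0.333 h the target reading of the dawn run stood 8.2 points above the late share of the substrate lost, against a scatter of 1.5 points. I therefore read the flat stretch as a descent towards the late share, with a maximum possibly hidden between the readings at 0.333 h and 0.833 h.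

**The forecast.** It gave 24.5% at 12 h, with the band from 0.28 h to 12 h, saying “there is no visible decay”. There we differed: it expected a plateau, I allowed a hump.

**The result.** The flask held most target at 0.411 h, 27.9%, with the band from 0.272 h to 0.675 h.

    substrate + partner → target (k = 0.620 M⁻¹ min⁻¹)
    substrate + rival reagent → side product (k = 0.0162 M⁻¹ min⁻¹)
    target ⇌ isomer of the product (K = 2.80, k = 0.123 min⁻¹)
    gas ⇌ partner, rate k4*(csat - [partner]) (kL = 0.563 min⁻¹)

**What stood.** The target and the isomer of the product relax with a half-life of 0.0692 h, short against the 12 h allowed, and the forward step alone has a half-life of 0.094 h. At 12.0 h the flask held 24.5% target beside 68.6% isomer of the product, which is thermodynamic control after a kinetic start, with 0% substrate left, so the late share read from the dawn run gives 24.7% target there. For the flask with 0.360 equiv of rival reagent, 0% substrate left at 12.0 h makes the late share give 24.7% target, and that flask held 25.2%.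

The runs were computed from invented constants; scatter was added.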